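The constants are invented, and the outcome is calculated.

The vessel holds a slurry: solid reagent releases partner into solution while starting material is dosed in, so two supplies run side by side.

    second substrate + partner ⇌ second product (K1 = 0.89 L mol⁻¹, k1 = 5.5 × 10⁻⁵ L mol⁻¹ s⁻¹)
    partner ⇌ dormant form (K2 = 6.0, k2 = 2.4 × 10⁻⁶ s⁻¹)
    solid reagent ⇌ partner, rate k3*(cs3 - [partner]) while solid is left; crystals form when [partner] > cs3 (cs3 = 0.46 M, k3 = 1.8 × 10⁻⁵ s⁻¹)
    second substrate + protic impurity → quenched substrate (k4 = 2.8 × 10⁻⁴ L mol⁻¹ s⁻¹)
    starting material + partner ⇌ target (K5 = 44 L mol⁻¹, k5 = 8.2 × 10⁻⁵ L mol⁻¹ s⁻¹)

| flask | starting material | second substrate | solid reagent | protic impurity | time | remark |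
|---|---|---|---|---|---|---|
| south-east | 1.1 M (fed, over 12 h) | 1.10 M | 1.16 M | 0.0220 M | 30 h | the fed solution adds 0.10 times the starting volume |
| north-west | 1.1 M (fed, over 12 h) | 1.10 M | 1.16 M | 0.0220 M | 40 h | the fed solution adds 0.10 times the starting volume |

- charges are per starting volume, the dose included; the dosed solution carries all of it
- given per volume of solution although it is solid: solid reagent
- at the start none of the solid reagent is in solution
- run time (south-east): 30 h

- which of these there is most of at the end, counted by the starting material in it, south-east (target / starting material)
- which of these there is most of at the end, counted by the starting material in it, north-west (target / starting material)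
- how much there is at the end of the one of these that leads, in percent of the starting material charged: south-east
- how much there is at the end of the one of these that leads, in percent of the starting material charged: north-west

The bench rule for a dosed flask says that starting material is consumed as it arrives, so that the feed paces the run. Here the feed enters at 0.0917 M h⁻¹, whereas the solid gives 0.0298 M h⁻¹ into a partner-free solution. The feed is faster by a factor of 3.08, and there the rule stops working: starting material piles up, and the end of the feed is no milestone.

My own reckoning therefore follows the partner. With the charge taken in the grown volume, 1.00 M, capture by starting material takes up partner with a constant of 0.295 h⁻¹, faster than the dissolution coefficient of 0.0648 h⁻¹, so this reckoning treats dissolution as the rate-limiting step. Setting what dissolves equal to what is captured puts partner near 0.0828 M. Starting material then decays in a pseudo-first-order way with constant 0.0244 h⁻¹, and the integral is a plain exponential, if the dose is counted as entering whole at mid-feed. The way back and the partner held by second substrate stay uncounted. The crossover time, the moment when target and starting material hold equal shares, is mid-feed plus the natural logarithm of two over that constant: 34.4 h. South-east is read earlier than this and north-west later, so the reckoning gives starting material at 55.6% for south-east and target at 56.4% for north-west.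

The forecast differs on south-east: it gave target at 52% there and target at 65% for north-west, saying of the narrow lead of target at the south-east reading that it “makes south-east the closer call”.

The south-east flask ends with starting material in the lead, at 53.2%. The north-west flask ends with target in the lead, at 61.6%. In north-west the two shares meet at 32.0 h, which is 2.40 h before the reckoned crossover time and still later than the south-east reading.

A neighbour of north-west charged with 0.44 M of starting material has its partner level reckoned at 0.163 M, so its crossover time is 20.4 h and the exponential leaves 80.5% as target at 40 h. The computed flask gives 76.8%.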